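**Plan**
- The retrosynthesis first cuts the C8–C9 CH2–CH2 bond of the octacosanoyl chain (C1 = ester carbonyl carbon), then the benzyl ester C(=O)–O bond of the C9 half-ester that results.
- Enabling feature: C8 and C9 are unbranched methylene carbons in a saturated chain with no heteroatom nearer than C1. Each can be uncovered as a primary alkyl radical from a carboxylate, so two carbons of like polarity are joined by anodic decarboxylative radical coupling (crossed Kolbe electrolysis).
- Forward: azelaic acid is mono-benzylated (step 1). Its free CO2H and that of heneicosanoic acid then leave as CO2 while the C8 and C20 pieces join (step 2), giving the target directly; the two carboxyl groups are the only activating groups and are removed in the coupling itself.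
- No ring is formed (the phenyl ring arrives intact in benzyl alcohol). The target has no stereocentre and no stereogenic double bond, so no stereocontrol is needed.

Key step: step 2

Remark: chain atoms are numbered from the ester carbonyl carbon (C1) to the terminal methyl (C28).

**Step 1**
Reactants: 1 azelaic acid (nonanedioic acid); 2 benzyl alcohol
Product: 3 monobenzyl azelate (9-(benzyloxy)-9-oxononanoic acid)
Conditions: 1 (2 equiv), 2 (1 equiv), TsOH·H2O (cat.), toluene, reflux, Dean–Stark; unreacted 1 removed by filtration from cold toluene and a hot-water wash, 3 separated from neutral material on silica
Reagents that add atoms: none
Why: Fischer esterification driven by azeotropic removal of water; the two carboxyl groups are equivalent and insulated by seven methylenes, so the excess of diacid should bias the statistical outcome towards the half-ester.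

**Step 2**
Reactants: 3 monobenzyl azelate; 4 heneicosanoic acid
Product: 5 benzyl octacosanoate
Conditions: Pt anode/Pt cathode, undivided cell, 3 (3 equiv), 4 (1 equiv), NaOMe (0.05 equiv per CO2H), MeOH–pyridine 3:1, 50 °C, constant current ca. 0.2 A cm⁻², stopped while the solution is still faintly acidic
Reagents that add atoms: none
Why: At the platinum anode the carboxylates of 3 and 4 are each oxidised by one electron to acyloxy radicals that lose CO2 at once, giving the 7-(benzyloxycarbonyl)heptyl and icosyl primary radicals in high local concentration in the carboxylate-covered anode layer, where they combine to form the C8–C9 bond, while the carboxyl protons are reduced to hydrogen at the cathode. The closest known reaction type is the crossed Kolbe electrolysis of a fatty acid with a dicarboxylic acid half-ester, the classical chain extension of long-chain acids. No ring is closed and no stereocentre is formed. The step needs cross-coupling to prevail over homo-coupling, which is only statistical and is biased by the three-fold excess of the cheap half-ester 3; the two homo-dimers (one a hydrocarbon, the other a diester) differ enough in polarity from the mono-ester 5 to be removed on silica. It also needs radical combination to win over further oxidation to cations, which the unbranched primary radical centres without any α-donor, the smooth Pt anode, the high current density and the weakly acidic medium should secure. The benzyl ester, seven methylenes from the radical centre, should survive because its arene is harder to oxidise than the carboxylate that blankets the anode and because the electrolysis is stopped before the solution turns basic, so that methanolysis is avoided.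

**Compound list**
1 | azelaic acid (nonanedioic acid) | OC(=O)CCCCCCCC(=O)O | starting material
2 | benzyl alcohol | OCc1ccccc1 | starting material
3 | monobenzyl azelate (9-(benzyloxy)-9-oxononanoic acid) | OC(=O)CCCCCCCC(=O)OCc1ccccc1 | intermediate
4 | heneicosanoic acid | CCCCCCCCCCCCCCCCCCCCC(=O)O | starting material
5 | benzyl octacosanoate | CCCCCCCCCCCCCCCCCCCCCCCCCCCC(=O)OCc1ccccc1 | target

Total step count: 2
Longest linear sequence: 2 steps

**Steps most likely to fail** (the route has only two steps; both are ranked)

1. Step 2. Possible failures are statistical homo-coupling that drains the valuable acid 4, passivation of the anode by deposition of waxy product, over-oxidation of the radicals to cations (non-Kolbe ether and alkene formation), and methanolysis of the benzyl ester if the medium turns alkaline near the end. The fallback sets out from benzyl alcohol 2 and comes back at 5, replacing the radical union by a polar copper-catalysed sp3–sp3 coupling across the same C8–C9 bond. Commercial 8-bromooctanoic acid is esterified with 2 (TsOH cat., toluene, Dean–Stark) to give benzyl 8-bromooctanoate F1. Commercial 1-bromoicosane is converted with Mg in THF into icosylmagnesium bromide F2. F2 is then added slowly to F1 with Li2CuCl4 (cat.) in THF–NMP at −10 to 0 °C, conditions under which an ester should be tolerated, to give 5.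

2. Step 1. Possible failures are unselective double esterification and a tedious separation of diacid, half-ester and diester. The fallback sets out from benzyl alcohol 2 and comes back at 3, building the half-ester by oxidative cleavage instead of desymmetrising a diacid. Commercial oleic acid is esterified with 2 (TsOH cat., toluene, Dean–Stark) to give benzyl oleate F3. Ozonolysis (O3, CH2Cl2–MeOH, −78 °C; then Me2S) cleaves the C9=C10 double bond to give benzyl 9-oxononanoate F4. Pinnick oxidation (NaClO2, NaH2PO4, 2-methyl-2-butene, t-BuOH–H2O) should then deliver 3 as a single mono-ester.

**Further compounds**
F1 | step 2 | benzyl 8-bromooctanoate | BrCCCCCCCC(=O)OCc1ccccc1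
F2 | step 2 | icosylmagnesium bromide | CCCCCCCCCCCCCCCCCCCC[Mg]Br
F3 | step 1 | benzyl oleate (benzyl (Z)-octadec-9-enoate) | CCCCCCCC/C=C\CCCCCCCC(=O)OCc1ccccc1
F4 | step 1 | benzyl 9-oxononanoate | O=CCCCCCCCC(=O)OCc1ccccc1
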